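## Structural features

The target joins two oxygen heterocycles through a doubly methyl-branched allyl unit. C6 of a 7-methoxy-2,2-dimethyl-2H-chromene (benzene ring A fused to pyran ring B) carries a CH(CH3) carbon, which is bonded to the CH end of a trisubstituted alkene. The other alkene carbon bears a methyl group and C2 of a 5-acetyl-6-hydroxybenzofuran (furan ring C fused to benzene ring D). The only stereocentre is the CH(CH3) carbon, S by the order ring A carbon > alkenyl > methyl > H. It is benzylic and allylic at once and has no stereogenic neighbour, so its configuration must come from a catalyst or reagent. The alkene is E (stereocentre trans to the benzofuran) and conjugated to ring C.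

Fragile points are:
- the electron-rich, styrene-like C3=C4 bond of ring B (acid, electrophiles, hydrogenation);
- the doubly activated C–H of the stereocentre (alkene migration toward ring A would erase it);
- the 2-alkenylbenzofuran, which protonates to a stabilised cation;
- the chelated ortho-hydroxyacetophenone of ring D, with an enolisable methyl ketone and an acidic phenol.

The real difficulty is twofold: making a lone benzylic methyl stereocentre enantioselectively without touching C3=C4, and fixing the E geometry of the neighbouring alkene by a stereospecific process. The key step uses the fact that the stereocentre carries only H, CH3, C6 of ring A and the chain. It therefore maps onto the β-carbon of an (E)-3-arylbut-2-enal, and the aldehyde carbon later becomes the alkene carbon on benzofuran C2.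

## Logic of the disconnections

23 from 21: the O–Si bond on ring D and the two ketal C–O bonds are cut, passing through 22. The free phenol and methyl ketone cannot coexist with n-BuLi or an amide base, so both are carried masked. Nothing is gained in skeleton. The forward step must be mild enough for C3=C4 and the alkenylbenzofuran, hence fluoride first and only dilute acid.

21 from 20: the C(sp2)–CH3 bond is cut. Bringing the methyl group in last by a stereoretentive cross-coupling means the alkene geometry is decided earlier, at the enolate stage. The forward step must proceed with retention and without alkene migration.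

20 from 18, through 19: the O–S bond is cut and the alkene returns to C=O plus CH2. In 18 the ketone has one enolisable position, and an aryl ketone of this type strongly prefers the Z enolate. The geometric problem is thus reduced to a kinetic deprotonation. The forward step needs O-sulfonylation without elimination, and the ring D ketone must stay masked.

18 from 17, and 17 from 8 and 15 through 16: the C–C bond between the carbonyl carbon and benzofuran C2 is cut. This is the most convergent cut, giving two halves of similar size, and C2–H is the most acidic C–H of 15. The forward steps need clean 1,2-addition to an enolisable aldehyde and a neutral oxidation. The stereocentre of 8 is β to the carbonyl and is not at risk.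

8 from 7: the Cβ–H and Cα–H bonds are removed, with no skeletal bond cut. The stereocentre is traced to a flat, easily made enal. The forward step needs one enantioface, chemoselectivity against C3=C4 and the aldehyde, and a geometrically pure 7.

7 from 5 through 6, and 5 from 2 and 3 through 4: the C=C bond is cut by carbonyl olefination, and the aldehyde is reached by one hydride reduction of the N-methoxy-N-methyl amide of 5. This route is one step shorter than going through an ester and an allylic alcohol. The forward steps need E selectivity, with removal of any Z isomer before the key step.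

2 from 1: the aryl–acyl bond at C6 is cut. C6 is para to the ring oxygen and ortho to the methoxy group, so it is the most nucleophilic unhindered position. The forward step needs a Lewis acid acylation gentle enough for C3=C4.

15 from 14, and 14 from 13: the ketal C–O bonds and the O–Si bond are cut. The phenol is silylated first because the chelated phenol blocks ketalisation. A silyl ether is chosen because it does not direct ortho-lithiation and is removed by fluoride. The ketalisation must be aprotic to keep the silyl ether.

13 from 10 through 11 and 12, and 10 from 9: ring C is cut at O1–C2 and C3–C3a, revealing an ortho-iodophenol and a two-carbon alkyne. The C–I bond is then cut. The forward steps need iodination at C5 of 9 and ring closure by the free 4-hydroxyl only.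

## Other disconnections considered

Alternative 1: The cut is the bond between the stereocentre and the alkene CH.
- Forward step: A1, 6-(1-ethoxyethyl)-2,2-dimethyl-2H-chromen-7-ol, is heated with the alkenylboronate A2 and a chiral brominated binaphthol. Loss of ethanol gives the ortho-quinone methide A3. The boronate, made chiral by exchange of its ethoxy groups, transfers the alkenyl group to the exocyclic carbon through a boron-bound cyclic transition state, with retention of alkene geometry, giving A4.
- In its favour: the stereocentre and the last skeletal bond form together on the complete framework. The E geometry is carried in from A2. No organolithium or enolate meets the chromene half.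
- Against it here: the exocyclic carbon of A3 bears a methyl group, so a 1,5-hydrogen shift can drain it before capture. A3 could also undergo hetero-Diels–Alder reaction with the C3=C4 bond of a second molecule. The method needs a free phenol, so A4 must be O-methylated next to a base-labile silyl ether and then desilylated. A2 needs its own stereodefined synthesis.
- Comparison: both plans reach the same E alkene and S centre. Mechanistically this route makes a C–C bond under small-molecule catalyst control, where the chosen plan makes C–H bonds under enzyme control. On convergence and on steps after the key step it is the better plan, and on predictability of the sense of induction it is at least equal. The chosen plan is safer for the chromene and needs no phenol exchange.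

Alternative 2: The cuts are both bonds at the stereocentre, C6–CH and CH–alkene.
- Forward step: the carbamate A6 is lithiated with s-BuLi and a chiral diamine. The carbanion adds to boronate A5 with retention, and the aryl group shifts from boron to carbon with inversion and loss of the carbamate, giving the benzylic boronic ester A7. The alkenyllithium A8 then adds to boron. Iodine and methoxide trigger the 1,2-shift and anti elimination, which should give A9 with retention at the stereocentre and inversion of the alkene geometry (Z reagent to E product).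
- In its favour: the configuration is set by the reagent and is independent of substrate shape. Both stereo-elements and two bonds arise in one operation from three modules. This is better than the chosen plan in predictability and equal in stereospecific control of the alkene.
- Against it here: iodine is an electrophile that the C3=C4 bond of ring B can also take up in the presence of methoxide. The ortho-methoxy boronate is hindered at both ate-complex stages. A5 needs prior C6 functionalisation of the chromene nucleus. A8 must be made as one geometric isomer. A9 still needs the same two deprotections.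
- Comparison: the structures assembled are the same. Mechanistically it relies on stoichiometric chiral base and cryogenic organolithium chemistry, against a catalytic aqueous reduction. The overall step count should be similar once the three modules are counted, so step economy is about equal.

Alternative 3: The cut is the C6–stereocentre bond together with one C–H bond of the new methyl group.
- Forward step: a zerovalent nickel source, Ni(cod)2, with a chiral ligand in an alcohol forms a nickel hydride, which adds to the terminal CH2 of diene A11 to give a π-allyl complex. Transmetalation from boronic acid A10 and reductive elimination at the CH(CH3) terminus would give A12.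
- In its favour: it is the most convergent of the four plans. The ketone is tolerated, so only the phenol is protected, and A12 is one deprotection from the target. On step economy after the key step it is better than the chosen plan.
- Against it here: the diene has a fully substituted inner terminus, unlike the 1-aryl dienes for which such hydroarylations are established, so 1,2- against 1,4-selectivity and enantioselectivity are open. The ortho-methoxy boronic acid is slow in transmetalation and prone to protodeboronation in alcohol. The nickel hydride may also engage the C3=C4 bond of A10. A10 and A11 each need several steps.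
- Comparison: the structure formed is the same. Mechanistically it creates the stereocentre in a C–C bond-forming step of uncertain scope, where the chosen plan uses a reduction with close precedent. It is shorter overall if it works, but it carries more risk at the key step.

Key step: step 4

Assumption: the yeast ene-reductase is taken to reduce the E enal 7 in the same facial sense as simpler (E)-3-arylbut-2-enals, which leads to the S aldehyde; a homologue of opposite preference would be used if this is not so.

## Route

Step 1
Reactants: 1 7-methoxy-2,2-dimethyl-2H-chromene (precocene 1)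
Product: 2 1-(7-methoxy-2,2-dimethyl-2H-chromen-6-yl)ethan-1-one
Conditions: AcCl, AlCl3 (complex preformed), CH2Cl2, −30 → −10 °C
Reagents that add atoms: acetyl chloride, CC(=O)Cl
Why: Friedel–Crafts acylation at C6, which is para to O1 and ortho to OMe, while C8 is flanked by two oxygens and C5 is meta to both. The preformed acylium salt and low temperature limit contact of C3=C4 with free acid.

Step 2
Reactants: 2 1-(7-methoxy-2,2-dimethyl-2H-chromen-6-yl)ethan-1-one; 3 diethyl {2-[methoxy(methyl)amino]-2-oxoethyl}phosphonate
Product: 5 (2E)-N-methoxy-3-(7-methoxy-2,2-dimethyl-2H-chromen-6-yl)-N-methylbut-2-enamide, via sodium phosphonate carbanion 4 (not isolated)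
Conditions: NaH, THF, 0 °C → reflux; chromatography to the pure E isomer
Reagents that add atoms: none
Why: Horner–Wadsworth–Emmons olefination of an aryl methyl ketone. Reversible addition and elimination favour the isomer with the aryl group trans to the carbonyl, and any Z isomer is removed here.

Step 3
Reactants: 5 (2E)-N-methoxy-3-(7-methoxy-2,2-dimethyl-2H-chromen-6-yl)-N-methylbut-2-enamide
Product: 7 (2E)-3-(7-methoxy-2,2-dimethyl-2H-chromen-6-yl)but-2-enal, via aluminium hemiaminal 6 (not isolated)
Conditions: i-Bu2AlH, THF, −78 °C; aq potassium sodium tartrate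
Reagents that add atoms: none
Why: Hydride reduction of an N-methoxy-N-methyl amide stops at the chelated hemiaminal 6, which gives the aldehyde only on hydrolysis. Attack is 1,2, so the E alkene and C3=C4 are untouched.

Step 4
Reactants: 7 (2E)-3-(7-methoxy-2,2-dimethyl-2H-chromen-6-yl)but-2-enal
Product: 8 (3S)-3-(7-methoxy-2,2-dimethyl-2H-chromen-6-yl)butanal
Conditions: OYE2 (ene-reductase, Saccharomyces cerevisiae), NADP+ (cat.), glucose dehydrogenase, D-glucose, KH2PO4/K2HPO4 buffer pH 7.0, DMSO (5% v/v), 30 °C
Reagents that add atoms: none
Why: The enal sits over the reduced flavin with its carbonyl oxygen hydrogen-bonded to the His/Asn pair of the yeast enzyme (His/His in many homologues); hydride passes from flavin N5 to Cβ and the active-site tyrosine protonates Cα from the opposite face, a net anti addition of H2, while glucose dehydrogenase restores NADPH from glucose. The closest known reaction type is the Old Yellow Enzyme or baker's-yeast reduction of (E)-3-arylbut-2-enals to (S)-3-arylbutanals and the derived alcohols. No ring is closed and no C–C bond is formed. The one new stereocentre, at Cβ, is controlled by the active site: the E enal has a single productive binding mode with the aryl group in the large pocket, so hydride should reach only the face that gives S. The Z isomer would be expected to bind flipped and give R, which is why 7 must be geometrically pure. The step needs chemoselectivity for the conjugated C=C over C3=C4 of ring B, the arene and the CHO group; only an alkene activated by the bound carbonyl accepts hydride, and an isolated enzyme free of alcohol dehydrogenases leaves the aldehyde alone. The new centre is β to the carbonyl and cannot be lost by enolisation, and Cα becomes CH2, so the face of protonation does not matter.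

Step 5
Reactants: 9 1-(2,4-dihydroxyphenyl)ethan-1-one (2,4-dihydroxyacetophenone)
Product: 10 1-(2,4-dihydroxy-5-iodophenyl)ethan-1-one
Conditions: ICl (1.0 equiv), AcOH, rt
Reagents that add atoms: iodine monochloride, ClI
Why: Electrophilic aromatic iodination. C5 is para to the chelated 2-hydroxyl, ortho to the free 4-hydroxyl and unhindered, whereas C3 lies between two oxygens and should resist the bulky electrophile in acid.

Step 6
Reactants: 10 1-(2,4-dihydroxy-5-iodophenyl)ethan-1-one
Product: 13 1-(6-hydroxy-1-benzofuran-5-yl)ethan-1-one, via silylethynyl phenol 11 (not isolated), via ethynyl phenol 12 (not isolated)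
Conditions: HC≡CSiMe3, PdCl2(PPh3)2 (cat.), CuI (cat.), Et3N, DMF, rt; then K2CO3 (cat.), MeOH, 60 °C
Reagents that add atoms: ethynyltrimethylsilane, C#C[Si](C)(C)C
Why: Sonogashira coupling at the C–I bond, methanolysis of the C–Si bond, then copper- and base-assisted 5-endo-dig addition of the adjacent 4-hydroxyl to the alkyne closes ring C. The chelated 2-hydroxyl cannot reach the alkyne.

Step 7
Reactants: 13 1-(6-hydroxy-1-benzofuran-5-yl)ethan-1-one
Product: 14 1-{6-[(tert-butyldimethylsilyl)oxy]-1-benzofuran-5-yl}ethan-1-one
Conditions: TBSCl, imidazole, DMF, rt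
Reagents that add atoms: tert-butyldimethylsilyl chloride, CC(C)(C)[Si](C)(C)Cl
Why: Silylation of the phenol breaks the chelate so the ketone can be ketalised. The bulky silyl ether does not direct lithiation to C7 and is later removed by fluoride.

Step 8
Reactants: 14 1-{6-[(tert-butyldimethylsilyl)oxy]-1-benzofuran-5-yl}ethan-1-one
Product: 15 tert-butyldimethyl{[5-(2-methyl-1,3-dioxolan-2-yl)-1-benzofuran-6-yl]oxy}silane
Conditions: (Me3SiOCH2)2, Me3SiOTf (cat.), CH2Cl2, −78 → −20 °C; pyridine quench
Reagents that add atoms: 1,2-bis(trimethylsilyloxy)ethane, C[Si](C)(C)OCCO[Si](C)(C)C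
Why: Silyl triflate-catalysed aprotic ketalisation, driven by formation of hexamethyldisiloxane, masks the enolisable methyl ketone. No protic acid is present, so the aryl silyl ether survives.

Step 9
Reactants: 15 tert-butyldimethyl{[5-(2-methyl-1,3-dioxolan-2-yl)-1-benzofuran-6-yl]oxy}silane; 8 (3S)-3-(7-methoxy-2,2-dimethyl-2H-chromen-6-yl)butanal
Product: 17 (3S)-1-{6-[(tert-butyldimethylsilyl)oxy]-5-(2-methyl-1,3-dioxolan-2-yl)-1-benzofuran-2-yl}-3-(7-methoxy-2,2-dimethyl-2H-chromen-6-yl)butan-1-ol (both C1 epimers), via 2-lithiobenzofuran 16 (not isolated)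
Conditions: n-BuLi, THF, −78 °C; then 8, −78 °C; H2O
Reagents that add atoms: none
Why: Deprotonation at C2, the most acidic C–H of a benzofuran, followed by 1,2-addition of the heteroaryllithium to the aldehyde. The carbinol centre forms unselectively but is removed in step 10, and the β stereocentre is untouched.

Step 10
Reactants: 17 (3S)-1-{6-[(tert-butyldimethylsilyl)oxy]-5-(2-methyl-1,3-dioxolan-2-yl)-1-benzofuran-2-yl}-3-(7-methoxy-2,2-dimethyl-2H-chromen-6-yl)butan-1-ol
Product: 18 (3S)-1-{6-[(tert-butyldimethylsilyl)oxy]-5-(2-methyl-1,3-dioxolan-2-yl)-1-benzofuran-2-yl}-3-(7-methoxy-2,2-dimethyl-2H-chromen-6-yl)butan-1-one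
Conditions: Dess–Martin periodinane, pyridine, CH2Cl2, 0 °C → rt
Reagents that add atoms: none
Why: Dess–Martin oxidation of a secondary alcohol under buffered, near-neutral conditions spares the ketal, the silyl ether and C3=C4. The stereocentre is β to the new ketone and cannot enolise.

Step 11
Reactants: 18 (3S)-1-{6-[(tert-butyldimethylsilyl)oxy]-5-(2-methyl-1,3-dioxolan-2-yl)-1-benzofuran-2-yl}-3-(7-methoxy-2,2-dimethyl-2H-chromen-6-yl)butan-1-one
Product: 20 (1Z,3S)-1-{6-[(tert-butyldimethylsilyl)oxy]-5-(2-methyl-1,3-dioxolan-2-yl)-1-benzofuran-2-yl}-3-(7-methoxy-2,2-dimethyl-2H-chromen-6-yl)but-1-en-1-yl trifluoromethanesulfonate, via potassium Z-enolate 19 (not isolated)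
Conditions: KN(SiMe3)2 (1.1 equiv), THF, −78 °C; then PhNTf2, −78 → 0 °C
Reagents that add atoms: N-phenylbis(trifluoromethanesulfonimide), O=S(=O)(N(c1ccccc1)S(=O)(=O)C(F)(F)F)C(F)(F)F
Why: The CH2 group is the only enolisable site, and aryl ketones give the Z enolate because the E enolate suffers A(1,3) strain between the heteroaryl group and the branched chain. O-Sulfonylation traps this geometry, and only a slight excess of base is used to avoid elimination to the alkyne.

Step 12
Reactants: 20 (1Z,3S)-1-{6-[(tert-butyldimethylsilyl)oxy]-5-(2-methyl-1,3-dioxolan-2-yl)-1-benzofuran-2-yl}-3-(7-methoxy-2,2-dimethyl-2H-chromen-6-yl)but-1-en-1-yl trifluoromethanesulfonate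
Product: 21 tert-butyl({2-[(2E,4S)-4-(7-methoxy-2,2-dimethyl-2H-chromen-6-yl)pent-2-en-2-yl]-5-(2-methyl-1,3-dioxolan-2-yl)-1-benzofuran-6-yl}oxy)dimethylsilane
Conditions: MeZnCl, Pd(PPh3)4 (cat.), THF, rt → 50 °C
Reagents that add atoms: methylzinc chloride, C[Zn]Cl
Why: Negishi coupling. Zerovalent palladium inserts into the alkenyl C–O bond and reductive elimination follows, both with retention, so the Z triflate gives the E alkene (the descriptor changes only because CH3 replaces O). The methyl group has no β-hydrogen and the neutral conditions leave the allylic stereocentre alone.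

Step 13
Reactants: 21 tert-butyl({2-[(2E,4S)-4-(7-methoxy-2,2-dimethyl-2H-chromen-6-yl)pent-2-en-2-yl]-5-(2-methyl-1,3-dioxolan-2-yl)-1-benzofuran-6-yl}oxy)dimethylsilane
Product: 23 1-{6-hydroxy-2-[(2E,4S)-4-(7-methoxy-2,2-dimethyl-2H-chromen-6-yl)pent-2-en-2-yl]-1-benzofuran-5-yl}ethan-1-one, via phenol ketal 22 (not isolated)
Conditions: Bu4NF, THF, 0 °C; then 1 M aq HCl, rt
Reagents that add atoms: water, O
Why: Fluoride cleaves the aryl O–Si bond, then dilute aqueous acid hydrolyses the aryl methyl ketone dioxolane through an aryl-stabilised oxocarbenium ion. The acid is kept weak and cold enough for C3=C4 and the alkenylbenzofuran, and the product is stabilised by the phenol–acetyl hydrogen bond.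

## Compound list

1 | 7-methoxy-2,2-dimethyl-2H-chromene (precocene 1) | COc1ccc2C=CC(C)(C)Oc2c1 | starting material
2 | 1-(7-methoxy-2,2-dimethyl-2H-chromen-6-yl)ethan-1-one | COc1cc2c(cc1C(C)=O)C=CC(C)(C)O2 | intermediate
3 | diethyl {2-[methoxy(methyl)amino]-2-oxoethyl}phosphonate | CCOP(=O)(CC(=O)N(C)OC)OCC | starting material
4 | sodium salt of the α-carbanion of 3 | [Na+].CCOP(=O)(OCC)[CH-]C(=O)N(C)OC | intermediate
5 | (2E)-N-methoxy-3-(7-methoxy-2,2-dimethyl-2H-chromen-6-yl)-N-methylbut-2-enamide | COc1cc2c(cc1/C(C)=C/C(=O)N(C)OC)C=CC(C)(C)O2 | intermediate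
6 | O-diisobutylaluminium N-methoxy-N-methyl hemiaminal of 7 | COc1cc2c(cc1/C(C)=C/C(O[Al](CC(C)C)CC(C)C)N(C)OC)C=CC(C)(C)O2 | intermediate
7 | (2E)-3-(7-methoxy-2,2-dimethyl-2H-chromen-6-yl)but-2-enal | COc1cc2c(cc1/C(C)=C/C=O)C=CC(C)(C)O2 | intermediate
8 | (3S)-3-(7-methoxy-2,2-dimethyl-2H-chromen-6-yl)butanal | COc1cc2c(cc1[C@@H](C)CC=O)C=CC(C)(C)O2 | intermediate
9 | 1-(2,4-dihydroxyphenyl)ethan-1-one | CC(=O)c1ccc(O)cc1O | starting material
10 | 1-(2,4-dihydroxy-5-iodophenyl)ethan-1-one | CC(=O)c1cc(I)c(O)cc1O | intermediate
11 | 1-{2,4-dihydroxy-5-[(trimethylsilyl)ethynyl]phenyl}ethan-1-one | CC(=O)c1cc(C#C[Si](C)(C)C)c(O)cc1O | intermediate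
12 | 1-(5-ethynyl-2,4-dihydroxyphenyl)ethan-1-one | CC(=O)c1cc(C#C)c(O)cc1O | intermediate
13 | 1-(6-hydroxy-1-benzofuran-5-yl)ethan-1-one | CC(=O)c1cc2ccoc2cc1O | intermediate
14 | 1-{6-[(tert-butyldimethylsilyl)oxy]-1-benzofuran-5-yl}ethan-1-one | CC(=O)c1cc2ccoc2cc1O[Si](C)(C)C(C)(C)C | intermediate
15 | tert-butyldimethyl{[5-(2-methyl-1,3-dioxolan-2-yl)-1-benzofuran-6-yl]oxy}silane | CC1(OCCO1)c1cc2ccoc2cc1O[Si](C)(C)C(C)(C)C | intermediate
16 | {6-[(tert-butyldimethylsilyl)oxy]-5-(2-methyl-1,3-dioxolan-2-yl)-1-benzofuran-2-yl}lithium | [Li]c1cc2cc(C3(C)OCCO3)c(O[Si](C)(C)C(C)(C)C)cc2o1 | intermediate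
17 | (3S)-1-{6-[(tert-butyldimethylsilyl)oxy]-5-(2-methyl-1,3-dioxolan-2-yl)-1-benzofuran-2-yl}-3-(7-methoxy-2,2-dimethyl-2H-chromen-6-yl)butan-1-ol, both C1 epimers | COc1cc2c(cc1[C@@H](C)CC(O)c1cc3cc(C4(C)OCCO4)c(O[Si](C)(C)C(C)(C)C)cc3o1)C=CC(C)(C)O2 | intermediate
18 | (3S)-1-{6-[(tert-butyldimethylsilyl)oxy]-5-(2-methyl-1,3-dioxolan-2-yl)-1-benzofuran-2-yl}-3-(7-methoxy-2,2-dimethyl-2H-chromen-6-yl)butan-1-one | COc1cc2c(cc1[C@@H](C)CC(=O)c1cc3cc(C4(C)OCCO4)c(O[Si](C)(C)C(C)(C)C)cc3o1)C=CC(C)(C)O2 | intermediate
19 | potassium (1Z,3S)-1-{6-[(tert-butyldimethylsilyl)oxy]-5-(2-methyl-1,3-dioxolan-2-yl)-1-benzofuran-2-yl}-3-(7-methoxy-2,2-dimethyl-2H-chromen-6-yl)but-1-en-1-olate | COc1cc2c(cc1[C@@H](C)/C=C(\[O-])c1cc3cc(C4(C)OCCO4)c(O[Si](C)(C)C(C)(C)C)cc3o1)C=CC(C)(C)O2.[K+] | intermediate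
20 | (1Z,3S)-1-{6-[(tert-butyldimethylsilyl)oxy]-5-(2-methyl-1,3-dioxolan-2-yl)-1-benzofuran-2-yl}-3-(7-methoxy-2,2-dimethyl-2H-chromen-6-yl)but-1-en-1-yl trifluoromethanesulfonate | COc1cc2c(cc1[C@@H](C)/C=C(\OS(=O)(=O)C(F)(F)F)c1cc3cc(C4(C)OCCO4)c(O[Si](C)(C)C(C)(C)C)cc3o1)C=CC(C)(C)O2 | intermediate
21 | tert-butyl({2-[(2E,4S)-4-(7-methoxy-2,2-dimethyl-2H-chromen-6-yl)pent-2-en-2-yl]-5-(2-methyl-1,3-dioxolan-2-yl)-1-benzofuran-6-yl}oxy)dimethylsilane | COc1cc2c(cc1[C@@H](C)/C=C(\C)c1cc3cc(C4(C)OCCO4)c(O[Si](C)(C)C(C)(C)C)cc3o1)C=CC(C)(C)O2 | intermediate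
22 | 2-[(2E,4S)-4-(7-methoxy-2,2-dimethyl-2H-chromen-6-yl)pent-2-en-2-yl]-5-(2-methyl-1,3-dioxolan-2-yl)-1-benzofuran-6-ol | COc1cc2c(cc1[C@@H](C)/C=C(\C)c1cc3cc(C4(C)OCCO4)c(O)cc3o1)C=CC(C)(C)O2 | intermediate
23 | 1-{6-hydroxy-2-[(2E,4S)-4-(7-methoxy-2,2-dimethyl-2H-chromen-6-yl)pent-2-en-2-yl]-1-benzofuran-5-yl}ethan-1-one | COc1cc2c(cc1[C@@H](C)/C=C(\C)c1cc3cc(C(C)=O)c(O)cc3o1)C=CC(C)(C)O2 | target

## Step count and risks

Total: 13 steps. Longest linear sequence: 9 steps (steps 1–4 then 9–13; the benzofuran arm, steps 5–8 then 9–13, is equally long).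

Step 4 (key step). The most likely failure is poor acceptance of the bulky ortho-methoxy bicyclic enal, seen as slow turnover or limited solubility. Incomplete facial selectivity is also possible if the aryl group forces a second binding mode, and any E to Z isomerisation of 7 in the buffer would erode enantiopurity. Fallback: from 7 to 8 by iminium-ion organocatalysis in place of the enzyme. A chiral 2-tert-butyl-3-methylimidazolidin-4-one trichloroacetate salt (enantiomer chosen for S) and a Hantzsch ester in CHCl3 at −30 °C effect a conjugate transfer hydrogenation. This is convergent for E and Z enal and ignores unactivated alkenes. It makes no new compound (F0) and returns to the route at 8.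

Step 1. The likely failure is acid-induced oligomerisation or HCl addition at the C3=C4 bond, or loss of the methyl ether ortho to the new ketone under AlCl3. Fallback: from 1, Vilsmeier–Haack formylation (POCl3, DMF, 0 °C → rt, aq NaOAc) at C6 should give 7-methoxy-2,2-dimethyl-2H-chromene-6-carbaldehyde F1. MeMgBr in THF at 0 °C would then give 1-(7-methoxy-2,2-dimethyl-2H-chromen-6-yl)ethan-1-ol F2, and MnO2 in CH2Cl2 would oxidise this benzylic alcohol to 2, where the route is rejoined. No strong Lewis acid is used in this sequence.

Step 5. The likely failure is iodination at C3 between the two hydroxyls, or double iodination, because both positions are activated. Fallback: from 9, bromination (Br2, AcOH, rt), which on this nucleus classically goes to C5, would give 1-(5-bromo-2,4-dihydroxyphenyl)ethan-1-one F3. Copper-free alkynylation of F3 with ethynyltrimethylsilane (Pd(OAc)2, XPhos, Et3N, MeCN, 80 °C), followed by the same methanolysis and ring closure, passes through 11 and 12 and returns to the route at 13.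

Step 13. The likely failure is acid-promoted protonation of the alkenylbenzofuran, leading to alkene migration or E/Z scrambling and loss of the stereocentre, or hydration of C3=C4, during ketal hydrolysis. Fallback: change the order so that acid never meets the alkenylbenzofuran. From 20, hydrolysis of the dioxolane (1 M aq HCl, THF, rt) at the acid-stable enol triflate stage would give (1Z,3S)-1-{5-acetyl-6-[(tert-butyldimethylsilyl)oxy]-1-benzofuran-2-yl}-3-(7-methoxy-2,2-dimethyl-2H-chromen-6-yl)but-1-en-1-yl trifluoromethanesulfonate F4. Negishi methylation (MeZnCl, Pd(PPh3)4, THF), which tolerates the free ketone, would give 1-{6-[(tert-butyldimethylsilyl)oxy]-2-[(2E,4S)-4-(7-methoxy-2,2-dimethyl-2H-chromen-6-yl)pent-2-en-2-yl]-1-benzofuran-5-yl}ethan-1-one F5. Bu4NF in THF at 0 °C with a neutral aqueous work-up then returns to the route at 23.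

## Further compounds

F0 | step 4 | none | none
F1 | step 1 | 7-methoxy-2,2-dimethyl-2H-chromene-6-carbaldehyde | COc1cc2c(cc1C=O)C=CC(C)(C)O2
F2 | step 1 | 1-(7-methoxy-2,2-dimethyl-2H-chromen-6-yl)ethan-1-ol (racemic) | COc1cc2c(cc1C(C)O)C=CC(C)(C)O2
F3 | step 5 | 1-(5-bromo-2,4-dihydroxyphenyl)ethan-1-one | CC(=O)c1cc(Br)c(O)cc1O
F4 | step 13 | (1Z,3S)-1-{5-acetyl-6-[(tert-butyldimethylsilyl)oxy]-1-benzofuran-2-yl}-3-(7-methoxy-2,2-dimethyl-2H-chromen-6-yl)but-1-en-1-yl trifluoromethanesulfonate | COc1cc2c(cc1[C@@H](C)/C=C(\OS(=O)(=O)C(F)(F)F)c1cc3cc(C(C)=O)c(O[Si](C)(C)C(C)(C)C)cc3o1)C=CC(C)(C)O2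
F5 | step 13 | 1-{6-[(tert-butyldimethylsilyl)oxy]-2-[(2E,4S)-4-(7-methoxy-2,2-dimethyl-2H-chromen-6-yl)pent-2-en-2-yl]-1-benzofuran-5-yl}ethan-1-one | COc1cc2c(cc1[C@@H](C)/C=C(\C)c1cc3cc(C(C)=O)c(O[Si](C)(C)C(C)(C)C)cc3o1)C=CC(C)(C)O2
A1 | alternative 1 | 6-(1-ethoxyethyl)-2,2-dimethyl-2H-chromen-7-ol (racemic) | CCOC(C)c1cc2C=CC(C)(C)Oc2cc1O
A2 | alternative 1 | diethyl [(1E)-2-{5-acetyl-6-[(tert-butyldimethylsilyl)oxy]-1-benzofuran-2-yl}prop-1-en-1-yl]boronate | CCOB(OCC)/C=C(\C)c1cc2cc(C(C)=O)c(O[Si](C)(C)C(C)(C)C)cc2o1
A3 | alternative 1 | (6E)-6-ethylidene-2,2-dimethyl-2H-chromen-7(6H)-one | C/C=C1\C=C2C=CC(C)(C)OC2=CC1=O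
A4 | alternative 1 | 1-{6-[(tert-butyldimethylsilyl)oxy]-2-[(2E,4S)-4-(7-hydroxy-2,2-dimethyl-2H-chromen-6-yl)pent-2-en-2-yl]-1-benzofuran-5-yl}ethan-1-one | Oc1cc2c(cc1[C@@H](C)/C=C(\C)c1cc3cc(C(C)=O)c(O[Si](C)(C)C(C)(C)C)cc3o1)C=CC(C)(C)O2
A5 | alternative 2 | 2-(7-methoxy-2,2-dimethyl-2H-chromen-6-yl)-4,4,5,5-tetramethyl-1,3,2-dioxaborolane | COc1cc2OC(C)(C)C=Cc2cc1B1OC(C)(C)C(C)(C)O1
A6 | alternative 2 | ethyl N,N-diisopropylcarbamate | CCOC(=O)N(C(C)C)C(C)C
A7 | alternative 2 | 2-[(1R)-1-(7-methoxy-2,2-dimethyl-2H-chromen-6-yl)ethyl]-4,4,5,5-tetramethyl-1,3,2-dioxaborolane | COc1cc2c(cc1[C@@H](C)B1OC(C)(C)C(C)(C)O1)C=CC(C)(C)O2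
A8 | alternative 2 | [(1Z)-2-[6-(methoxymethoxy)-5-(2-methyl-1,3-dioxolan-2-yl)-1-benzofuran-2-yl]prop-1-en-1-yl]lithium | [Li]/C=C(/C)c1cc2cc(C3(C)OCCO3)c(OCOC)cc2o1
A9 | alternative 2 | 2-[(2E,4S)-4-(7-methoxy-2,2-dimethyl-2H-chromen-6-yl)pent-2-en-2-yl]-6-(methoxymethoxy)-5-(2-methyl-1,3-dioxolan-2-yl)-1-benzofuran | COc1cc2c(cc1[C@@H](C)/C=C(\C)c1cc3cc(C4(C)OCCO4)c(OCOC)cc3o1)C=CC(C)(C)O2
A10 | alternative 3 | (7-methoxy-2,2-dimethyl-2H-chromen-6-yl)boronic acid | COc1cc2OC(C)(C)C=Cc2cc1B(O)O
A11 | alternative 3 | 1-{6-(methoxymethoxy)-2-[(2E)-penta-2,4-dien-2-yl]-1-benzofuran-5-yl}ethan-1-one | C=C/C=C(\C)c1cc2cc(C(C)=O)c(OCOC)cc2o1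
A12 | alternative 3 | 1-{2-[(2E,4S)-4-(7-methoxy-2,2-dimethyl-2H-chromen-6-yl)pent-2-en-2-yl]-6-(methoxymethoxy)-1-benzofuran-5-yl}ethan-1-one | COc1cc2c(cc1[C@@H](C)/C=C(\C)c1cc3cc(C(C)=O)c(OCOC)cc3o1)C=CC(C)(C)O2
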